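**Retrosynthetic overview**
1. The maleimide C=C is reached by a double-bond shift from an exocyclic benzylidene succinimide. That comes from a phosphine-mediated olefination joining a chroman-7-carbaldehyde with 3-(4-hydroxyphenyl)maleimide. The imide ring and both benzene rings are bought.
2. The aldehyde comes from the 7-bromochroman-3-ol by Br/Li exchange and DMF. The alcohol comes from 7-bromo-2,2-dimethylchroman-3-one by CBS reduction, which sets C3.
3. The dihydropyran ring of the ketone comes from the five-membered ring of a 3-methylidene-2,2-dimethyl-2,3-dihydrobenzofuran. An iodine(III)-induced 1,2-aryl shift pulls the exocyclic =CH2 into the ring as C4 and leaves the oxygen on C3.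
4. Enabling feature: C4 is a bare CH2 between arene carbon C4a and carbinol carbon C3, O1 on C8a is ortho to C4a, and C2 is quaternary. Excising C4 therefore gives a dihydrofuran ring that cannot aromatise and whose aryl carbon is an activated migrating group.
5. Ring order: the dihydrofuran ring is made by 5-exo-dig reductive Heck cyclisation of an aryl 1,1-dimethylpropargyl ether, then enlarged to the dihydropyran ring.

Key step: step 3

Remark: the structure is read as drawn, so the CH2 arm stands on C7 of the chroman (para to C4a, meta to O1) and C3 is S.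

Step 1
Reactants: 1 5-bromo-2-iodophenol; 2 3-chloro-3-methylbut-1-yne
Product: 3 4-bromo-1-iodo-2-[(2-methylbut-3-yn-2-yl)oxy]benzene
Conditions: CuCl2·2H2O (1 mol%), DBU, MeCN, 0 °C
Reagents that add atoms: none
Why: Copper-catalysed propargylic substitution of a tertiary propargyl chloride by a phenoxide forms the hindered O1–C2 tertiary aryl ether under mild base, and halogenated (more acidic) phenols are good partners.

Step 2
Reactants: 3 4-bromo-1-iodo-2-[(2-methylbut-3-yn-2-yl)oxy]benzene
Product: 4 6-bromo-2,2-dimethyl-3-methylidene-2,3-dihydro-1-benzofuran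
Conditions: Pd(OAc)2 (5 mol%), PPh3 (10 mol%), HCO2Na, DMF, 60 °C
Reagents that add atoms: none
Why: In this reductive Heck cyclisation, oxidative addition should take C–I before C–Br, syn 5-exo-dig carbopalladation closes the dihydrofuran ring, formate delivers hydride to the vinylpalladium, and the quaternary C2 blocks isomerisation to a benzofuran, while 60 °C is well below the Claisen threshold of the ether.

Step 3
Reactants: 4 6-bromo-2,2-dimethyl-3-methylidene-2,3-dihydro-1-benzofuran
Product: 6 7-bromo-2,2-dimethylchroman-3-one, via alkyl(phenyl)iodonium tosylate 5 (not isolated)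
Conditions: PhI(OH)OTs (1.05 equiv), MeOH–H2O 95:5, 0 °C → rt; dilute aq. HCl work-up
Reagents that add atoms: water, O
Why: This is the iodine(III)-mediated oxidative rearrangement of an exocyclic styrene, the reaction type known for turning 1-methylidenebenzocycloalkanes into ring-enlarged β-benzocycloalkanones: iodine(III) adds to the unhindered =CH2 terminus and methanol to the O1-stabilised benzylic C3, giving 5. Loss of iodobenzene from the primary carbon is assisted by the aryl carbon C3a, which bridges (phenonium ion, a 3-exo spiro bridge; no ring is closed from an open chain) and then shifts from C3 to the former =CH2 carbon, so the ring O1–C2–C3–C3a–C7a becomes the ring O1–C2–C3–C4–C4a–C8a without being opened. The methoxy-stabilised cation left at C3 is hydrolysed in the wet acidic medium, so one operation makes the C4–C4a bond, sets the ring size and places the oxygen on C3 next to the quaternary C2. No stereocentre is created; C3 becomes a carbonyl flanked by a quaternary carbon and a CH2, which suits the reagent-controlled reduction that follows. The selectivity needed is aryl over C2-alkyl migration (the latter would lead to the 4-chromanone); the ring oxygen ortho to the migrating carbon stabilises the phenonium ion, and the same oxygen inductively deactivates C2. About one equivalent of oxidant at or below room temperature should prevent α-oxidation of the product.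

Step 4
Reactants: 6 7-bromo-2,2-dimethylchroman-3-one
Product: 7 (3S)-7-bromo-2,2-dimethyl-3,4-dihydro-2H-chromen-3-ol
Conditions: (R)-Me-CBS oxazaborolidine (10 mol%), BH3·SMe2, THF, −20 °C; MeOH quench, aq. work-up
Reagents that add atoms: none
Why: In this Corey–Bakshi–Shibata reduction the quaternary C2 acts as the large group and C4H2 as the small one, as in tert-alkyl methyl ketones where the (S)-catalyst gives the R alcohol, so the (R)-catalyst should deliver hydride to the face that gives (3S), and aryl bromide and ether are inert to borane.

Step 5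
Reactants: 7 (3S)-7-bromo-2,2-dimethyl-3,4-dihydro-2H-chromen-3-ol
Product: 8 (3S)-3-hydroxy-2,2-dimethyl-3,4-dihydro-2H-chromene-7-carbaldehyde
Conditions: n-BuLi (2.2 equiv), THF, −78 °C; DMF, −78 → 0 °C; H2O
Reagents that add atoms: N,N-dimethylformamide, CN(C)C=O
Why: The first equivalent of base forms the alkoxide and the second performs Br/Li exchange, the aryllithium is formylated by DMF (Bouveault-type formylation), and the C3 carbinol centre is not touched.

Step 6
Reactants: 9 4-aminophenol; 10 maleimide
Product: 12 3-(4-hydroxyphenyl)-1H-pyrrole-2,5-dione, via 4-hydroxybenzenediazonium tetrafluoroborate 11 (not isolated)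
Conditions: t-BuONO, aq. HBF4, MeOH, 0 °C; then 10 (2 equiv), Pd(OAc)2 (5 mol%), MeOH, 25–40 °C
Reagents that add atoms: none
Why: Base-free Heck–Matsuda arylation suits electron-rich phenol diazonium salts and leaves the free OH and NH alone, the β-hydride elimination in the ring becomes possible after epimerisation through the palladium O-enolate, and excess maleimide suppresses a second arylation.

Step 7
Reactants: 8 (3S)-3-hydroxy-2,2-dimethyl-3,4-dihydro-2H-chromene-7-carbaldehyde; 12 3-(4-hydroxyphenyl)-1H-pyrrole-2,5-dione
Product: 14 (4E)-3-(4-hydroxyphenyl)-4-{[(3S)-3-hydroxy-2,2-dimethyl-3,4-dihydro-2H-chromen-7-yl]methylidene}pyrrolidine-2,5-dione (epimers at C3 of the imide ring), via phosphorus ylide 13 (not isolated)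
Conditions: 12, PPh3 (1.1 equiv), THF, 60 °C; then 8, EtOH, reflux
Reagents that add atoms: none
Why: Phosphine addition to the unsubstituted maleimide carbon reverses the polarity of this acceptor carbon (stabilised ylide 13 after proton shift), so two electrophilic carbons are joined by a Wittig olefination that tolerates OH, ArOH and NH, and the new imide C3 centre (unselective) and the alkene geometry are both erased in step 8.

Step 8
Reactants: 14 (4E)-3-(4-hydroxyphenyl)-4-{[(3S)-3-hydroxy-2,2-dimethyl-3,4-dihydro-2H-chromen-7-yl]methylidene}pyrrolidine-2,5-dione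
Product: 15 asperimide C
Conditions: Et3N (5 equiv), MeCN, reflux
Reagents that add atoms: none
Why: This is the known base-mediated alkylidenesuccinimide-to-maleimide isomerisation (1,3-prototropic shift through the extended imide dienolate), in which the doubly activated imide C3–H is removed and the proton returns to the exocyclic carbon, driven by a tetrasubstituted maleimide conjugated with both carbonyls and the 4-hydroxyphenyl donor, while C3 of the chroman is not acidic and stays S.

**Compound list**
1 | 5-bromo-2-iodophenol | Oc1cc(Br)ccc1I | starting material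
2 | 3-chloro-3-methylbut-1-yne | C#CC(C)(C)Cl | starting material
3 | 4-bromo-1-iodo-2-[(2-methylbut-3-yn-2-yl)oxy]benzene | C#CC(C)(C)Oc1cc(Br)ccc1I | intermediate
4 | 6-bromo-2,2-dimethyl-3-methylidene-2,3-dihydro-1-benzofuran | C=C1c2ccc(Br)cc2OC1(C)C | intermediate
5 | [(6-bromo-3-methoxy-2,2-dimethyl-2,3-dihydro-1-benzofuran-3-yl)methyl](phenyl)iodonium tosylate (racemic, not isolated) | COC1(C[I+]c3ccccc3)c2ccc(Br)cc2OC1(C)C.Cc1ccc(cc1)S(=O)(=O)[O-] | intermediate
6 | 7-bromo-2,2-dimethylchroman-3-one | CC1(C)Oc2cc(Br)ccc2CC1=O | intermediate
7 | (3S)-7-bromo-2,2-dimethyl-3,4-dihydro-2H-chromen-3-ol | CC1(C)Oc2cc(Br)ccc2C[C@@H]1O | intermediate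
8 | (3S)-3-hydroxy-2,2-dimethyl-3,4-dihydro-2H-chromene-7-carbaldehyde | CC1(C)Oc2cc(C=O)ccc2C[C@@H]1O | intermediate
9 | 4-aminophenol | Nc1ccc(O)cc1 | starting material
10 | maleimide (1H-pyrrole-2,5-dione) | O=C1C=CC(=O)N1 | starting material
11 | 4-hydroxybenzenediazonium tetrafluoroborate (not isolated) | Oc1ccc(cc1)[N+]#N.F[B-](F)(F)F | intermediate
12 | 3-(4-hydroxyphenyl)-1H-pyrrole-2,5-dione | O=C1C=C(c2ccc(O)cc2)C(=O)N1 | intermediate
13 | 3-(4-hydroxyphenyl)-4-(triphenyl-λ5-phosphanylidene)pyrrolidine-2,5-dione (racemic, not isolated) | O=C1NC(=O)C(c2ccc(O)cc2)C1=P(c3ccccc3)(c4ccccc4)c5ccccc5 | intermediate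
14 | (4E)-3-(4-hydroxyphenyl)-4-{[(3S)-3-hydroxy-2,2-dimethyl-3,4-dihydro-2H-chromen-7-yl]methylidene}pyrrolidine-2,5-dione (both epimers at imide C3) | CC1(C)Oc2cc(/C=C3/C(=O)NC(=O)C3c4ccc(O)cc4)ccc2C[C@@H]1O | intermediate
15 | asperimide C, 3-{[(3S)-3-hydroxy-2,2-dimethyl-3,4-dihydro-2H-chromen-7-yl]methyl}-4-(4-hydroxyphenyl)-1H-pyrrole-2,5-dione | CC1(C)Oc2cc(CC3=C(c4ccc(O)cc4)C(=O)NC3=O)ccc2C[C@@H]1O | target

Total step count: 8. Longest linear sequence: 7 steps (1–5, 7, 8).

**Steps most likely to fail**

Step 3. Methanol capture at the crowded C3 may lag behind proton loss to an alkenyliodonium salt. The alkyl carbon C2 may migrate in place of the aryl carbon. The enolisable product may also be oxidised further.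
The fallback sets out from 4 and returns at 6. NBS in aqueous acetone should add bromine to the CH2 terminus and water to C3, giving the bromohydrin 6-bromo-3-(bromomethyl)-2,2-dimethyl-2,3-dihydro-1-benzofuran-3-ol F1. Silver tetrafluoroborate in CH2Cl2 then abstracts the primary bromide. This is a halohydrin semipinacol rearrangement, the halide counterpart of the Tiffeneau–Demjanov ring enlargement, so the free hydroxyl drives the same aryl shift directly to the ketone without any oxidant left in the flask.

Step 7. Phosphine addition to the donor-substituted maleimide may be slow and reversible, and the hindered stabilised ylide may not engage the aldehyde.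
The fallback sets out from 8 and returns at 15, building the imide ring instead of buying it.
- Horner–Wadsworth–Emmons reaction of 8 with methyl 2-[(tert-butyldimethylsilyl)oxy]-2-(dimethoxyphosphoryl)acetate (LiHMDS, THF) gives the silyl enol ether methyl 2-[(tert-butyldimethylsilyl)oxy]-3-[(3S)-3-hydroxy-2,2-dimethyl-3,4-dihydro-2H-chromen-7-yl]prop-2-enoate F2.
- Et3N·3HF releases the arylpyruvate methyl 3-[(3S)-3-hydroxy-2,2-dimethyl-3,4-dihydro-2H-chromen-7-yl]-2-oxopropanoate F3.
- Condensation of F3 with commercial 2-(4-hydroxyphenyl)acetamide and excess KOtBu in THF (the α-keto ester/arylacetamide maleimide synthesis) closes the maleimide.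

Step 8. The double-bond migration may stop at an equilibrium mixture, or the base may attack the imide.
The fallback sets out from 14 and returns at 15. Hydrogenation (H2, Pd/C, EtOAc) removes the exocyclic alkene and gives 3-{[(3S)-3-hydroxy-2,2-dimethyl-3,4-dihydro-2H-chromen-7-yl]methyl}-4-(4-hydroxyphenyl)pyrrolidine-2,5-dione F4. DDQ in dioxane then dehydrogenates the succinimide. Hydride is taken from the p-hydroxybenzylic imide carbon (quinone methide), and tautomerisation places the C=C inside the ring irreversibly.

**Further compounds**
F1 | step 3 | 6-bromo-3-(bromomethyl)-2,2-dimethyl-2,3-dihydro-1-benzofuran-3-ol (racemic) | OC1(CBr)c2ccc(Br)cc2OC1(C)C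
F2 | step 7 | methyl 2-[(tert-butyldimethylsilyl)oxy]-3-[(3S)-3-hydroxy-2,2-dimethyl-3,4-dihydro-2H-chromen-7-yl]prop-2-enoate (E/Z mixture) | CC1(C)Oc2cc(C=C(O[Si](C)(C)C(C)(C)C)C(=O)OC)ccc2C[C@@H]1O
F3 | step 7 | methyl 3-[(3S)-3-hydroxy-2,2-dimethyl-3,4-dihydro-2H-chromen-7-yl]-2-oxopropanoate | CC1(C)Oc2cc(CC(=O)C(=O)OC)ccc2C[C@@H]1O
F4 | step 8 | 3-{[(3S)-3-hydroxy-2,2-dimethyl-3,4-dihydro-2H-chromen-7-yl]methyl}-4-(4-hydroxyphenyl)pyrrolidine-2,5-dione (diastereomer mixture at the imide ring) | CC1(C)Oc2cc(CC3C(=O)NC(=O)C3c4ccc(O)cc4)ccc2C[C@@H]1O
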